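Even with nothing wasted, this flask cannot bring all its L to X: each X takes two E, so 0.900 M of E on 1.0 M of L allows 45.0%, and E is the limiting reagent. That is the bench rule: two E per X.

| setting | summer | flask |
|---|---|---|
| L | 1 M | 1.0 M |
| E | 0.90 M | 0.900 M |
| remark | the very flask that is asked about, followed so far |  |
| time |  | 8.0 d |

- summer (time / h: X / %, L / %): 20.0: 4.0, 66.5; 40.0: 9.3, 55.1; 60.0: 15.1, 48.5; 72.0: 16.0, 47.0; 96.0: 20.0, 42.9; 120: 20.7, 41.4

(each reading ± 1 percentage point)

- what is added takes up no volume worth counting
- what was read earlier has a scatter of 1 percentage point, one standard deviation
- a reading or a percentage of X counts all its forms, free or not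

- south-east: at 8.0 d add L, 50.0% of the amount charged, then wait 8.0 d
- north: at 8.0 d add E, 50.0% of the amount charged, then wait 8.0 d
- east: change nothing and wait 8.0 d more

- X, in percent of the L first charged, at 8.0 d
- what to do for the largest gain in X; "none" if nothing gains more than 2 percentage points (south-east / north / east / none)
- X present, in percent of the L first charged, after south-east
- X present, in percent of the L first charged, after north

We test the rule by counting turnovers. We count as if each E spent either takes an L to the mono adduct, so L falls by one, or takes a mono adduct to X, so X rises by one; any further use of E escapes this count. E spent by this count is the fall in L plus the rise in X, and at 120 h the readings of this flask give 79.3% of the L charged. The rule would then put X at 39.6%, but the reading is 20.7%, less, so X stands at 26.1% of the E spent by this count. That is the border of the rule for the charge as a whole.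

The later readings do better. The late share, the rise in X divided by the rise in X plus the fall in L between two readings, is 45.4% from 40.0 h to 120 h, close to one E in two. By this count, as an estimate, E worth 10.7% of the L charged remained at 120 h, so we expect X at 8.0 d between the last reading and 25.6%. South-east brings no new E. North brings E worth 45.0% of the L charged, and at the late share that is a gain of 20 percentage points, so we choose north.

The forecast gives 23% now, 24% after south-east, 46% after north, and chooses north. Its gain for north, 23 points, is larger than ours. Its ground: “X is slowing because E is nearly exhausted, not necessarily because of equilibrium”.

The flask gives 21.8% now, 22.1% after south-east and 41.9% after north, and the best choice is north.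

    L + E → G (k = 7.80 × 10⁻⁶ /M/s)
    E + G → X (k = 8.50 × 10⁻⁶ /M/s)
    E + X → D (k = 1.30 × 10⁻⁵ /M/s)
    E + D ⇌ J (K = 3.00 /M, k = 1.40 × 10⁻⁵ /M/s)
    Z ⇌ X, rate k5*(cs5 - [X]) while solid is left; crystals form when [X] > cs5 (solubility = 26.0 mM, k = 0.00190 /s)

In this flask the gain in X after north is 44.6% of the E added, against the late share of 45.4%. A neighbour flask charged with 1.5 M of E, reckoned from this flask at the late share, comes to 49.0%, and it holds 47.5%. In this flask the half-life of dissolved X by the making of D is 68 d at the asked time, longer than the 8.0 d of the run. D stands at 3.05% at 192 h, against 21.8% of X.

Readings and results are calculated with made-up constants; the scatter is artificial.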